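**Strategy.** Ligraminol D is cut at C8, its only stereocentre: a CH that carries C7 (the benzylic CH2 of dimethoxyphenyl ring A), the ether oxygen to C4' of guaiacyl ring B, and C9. Because these are three different groups on one carbon, C8 is brought in as a dichloromethyl carbenoid on boron. In one operation, a Matteson homologation of a chiral benzylboronate followed by aryloxide substitution forms C7–C8 and C8–O and sets C8; boron remains as the handle for C9. The precursor is the 3,4-dimethoxybenzylboronic ester of (R,R)-1,2-dicyclohexylethane-1,2-diol; eugenol supplies ring B.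

Key step: step 2

Assumption: the (R,R)-diol steers the first migration to the (S)-chloride 9, the sense established for C2-symmetric (R,R)-diol boronic esters; if a trial showed the other sense, the (S,S)-diol would replace 2 and nothing else would change.

Step 1
Reactants: 1 3,4-dimethoxybenzyl chloride; 2 (1R,2R)-1,2-dicyclohexylethane-1,2-diol
Product: 5 (4R,5R)-4,5-dicyclohexyl-2-(3,4-dimethoxybenzyl)-1,3,2-dioxaborolane, via Grignard reagent 3 (not isolated), via boronic acid 4 (not isolated)
Conditions: Mg, 2-MeTHF, 0 °C, slow addition of 1; B(OMe)3, −78 °C → rt; 1 M HCl, Et2O extraction; then 2, MgSO4, Et2O, rt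
Reagents that add atoms: trimethyl borate, COB(OC)OC
Why: Magnesium insertion into the benzylic chloride (slow addition in 2-MeTHF to hold back Wurtz coupling), Grignard borylation with a trialkyl borate and condensation of the boronic acid with a 1,2-diol are standard reactions that form no stereocentre and leave the two diol centres untouched.

Step 2
Reactants: 5 (4R,5R)-4,5-dicyclohexyl-2-(3,4-dimethoxybenzyl)-1,3,2-dioxaborolane; 6 dichloromethane; 7 eugenol
Product: 11 (4R,5R)-2-[(1R)-1-(4-allyl-2-methoxyphenoxy)-2-(3,4-dimethoxyphenyl)ethyl]-4,5-dicyclohexyl-1,3,2-dioxaborolane, via (dichloromethyl)lithium 8 (not isolated), via alpha-chloro boronate 9 (not isolated), via sodium eugenolate 10 (not isolated)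
Conditions: 6, n-BuLi, THF, −100 °C; 5; ZnCl2, −100 °C → rt; pentane/aq NH4Cl wash, dried solution switched to THF without taking to dryness; then 10 (from 7, NaH, THF, 0 °C), DMSO, 0 °C → rt
Reagents that add atoms: none
Why: (Dichloromethyl)lithium 8 adds to the boron of 5 to give a tetracoordinate borate, and ZnCl2 then triggers the 1,2-shift of the C7 benzyl group from boron to carbon with loss of one chloride (Matteson homologation), which should give 9. Aryloxide 10 next binds boron and migrates to C8 anti to the remaining C–Cl bond, so the C8–O bond forms with inversion; the closest known reaction type is the Matteson homologation–alkoxide substitution sequence of chiral diol boronic esters, here run with an aryloxide as the oxygen nucleophile. No ring closes. The C8 stereocentre is controlled by the C2-symmetric (R,R)-diol on boron, which decides which of the two diastereotopic chlorides leaves in the first shift [(S)-9], and by the stereospecific inversion in the second shift [(R)-11]. The step needs high diastereoselection in the first shift, secured by the auxiliary together with ZnCl2 (which also ties up chloride that would epimerise 9), and O- instead of C-alkylation of the ambident phenoxide, secured because the nucleophile is delivered from a B–O borate. The salts are washed out before 10 is added so that zinc does not sequester the aryloxide and free chloride is kept low during the slower second shift.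

Step 3
Reactants: 11 (4R,5R)-2-[(1R)-1-(4-allyl-2-methoxyphenoxy)-2-(3,4-dimethoxyphenyl)ethyl]-4,5-dicyclohexyl-1,3,2-dioxaborolane; 12 bromochloromethane
Product: 16 ligraminol D, via (chloromethyl)lithium 13 (not isolated), via beta-aryloxy boronate 14 (not isolated), via 9-BBN adduct 15 (not isolated)
Conditions: 12, n-BuLi, THF, −78 °C → rt; 9-BBN (9-borabicyclo[3.3.1]nonane), THF, rt; 30% H2O2 then 2 M NaOH, 0 °C → rt
Reagents that add atoms: hydrogen peroxide, OO
Why: The Matteson homologation with (chloromethyl)lithium made in the flask moves C8 from boron to the new C9 with retention, Brown hydroboration with 9-BBN then adds anti-Markovnikov to the terminal alkene while the hindered boronic ester is inert, and alkaline peroxide oxidises both C–B bonds with retention before the aryloxide can be lost by β-elimination, so no stereocentre is formed or disturbed (C8 changes from R to S only because CH2OH outranks C7).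

**Compound list**

1 | 3,4-dimethoxybenzyl chloride | COc1ccc(CCl)cc1OC | starting material
2 | (1R,2R)-1,2-dicyclohexylethane-1,2-diol | O[C@H](C1CCCCC1)[C@H](O)C1CCCCC1 | starting material
3 | (3,4-dimethoxybenzyl)magnesium chloride | COc1ccc(C[Mg]Cl)cc1OC | intermediate
4 | (3,4-dimethoxybenzyl)boronic acid | COc1ccc(CB(O)O)cc1OC | intermediate
5 | (4R,5R)-4,5-dicyclohexyl-2-(3,4-dimethoxybenzyl)-1,3,2-dioxaborolane | COc1ccc(CB2O[C@H](C3CCCCC3)[C@@H](C3CCCCC3)O2)cc1OC | intermediate
6 | dichloromethane | ClCCl | starting material
7 | eugenol (4-allyl-2-methoxyphenol) | COc1cc(CC=C)ccc1O | starting material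
8 | (dichloromethyl)lithium | [Li]C(Cl)Cl | intermediate
9 | (4R,5R)-2-[(1S)-1-chloro-2-(3,4-dimethoxyphenyl)ethyl]-4,5-dicyclohexyl-1,3,2-dioxaborolane | COc1ccc(C[C@H](B2O[C@H](C3CCCCC3)[C@@H](C3CCCCC3)O2)Cl)cc1OC | intermediate
10 | sodium 4-allyl-2-methoxyphenoxide (sodium eugenolate) | COc1cc(CC=C)ccc1[O-].[Na+] | intermediate
11 | (4R,5R)-2-[(1R)-1-(4-allyl-2-methoxyphenoxy)-2-(3,4-dimethoxyphenyl)ethyl]-4,5-dicyclohexyl-1,3,2-dioxaborolane | COc1ccc(C[C@@H](B2O[C@H](C3CCCCC3)[C@@H](C3CCCCC3)O2)Oc2ccc(CC=C)cc2OC)cc1OC | intermediate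
12 | bromochloromethane | ClCBr | starting material
13 | (chloromethyl)lithium | [Li]CCl | intermediate
14 | (4R,5R)-2-[(2R)-2-(4-allyl-2-methoxyphenoxy)-3-(3,4-dimethoxyphenyl)propyl]-4,5-dicyclohexyl-1,3,2-dioxaborolane | COc1ccc(C[C@@H](CB2O[C@H](C3CCCCC3)[C@@H](C3CCCCC3)O2)Oc2ccc(CC=C)cc2OC)cc1OC | intermediate
15 | 9-{3-[4-({(2R)-1-[(4R,5R)-4,5-dicyclohexyl-1,3,2-dioxaborolan-2-yl]-3-(3,4-dimethoxyphenyl)propan-2-yl}oxy)-3-methoxyphenyl]propyl}-9-borabicyclo[3.3.1]nonane | COc1ccc(C[C@@H](CB2O[C@H](C3CCCCC3)[C@@H](C3CCCCC3)O2)Oc2ccc(CCCB3C4CCCC3CCC4)cc2OC)cc1OC | intermediate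
16 | ligraminol D, (2S)-3-(3,4-dimethoxyphenyl)-2-[4-(3-hydroxypropyl)-2-methoxyphenoxy]propan-1-ol | COc1ccc(C[C@@H](CO)Oc2ccc(CCCO)cc2OC)cc1OC | target

**Total step count:** 3. **Longest linear sequence:** 3 steps (1 → 5 → 11 → 16).

**Steps most likely to fail**

Step 2. The aryloxide is a weaker and more hindered donor than an alkoxide, so it may bind boron and migrate only slowly. In that time chloride exchange could epimerise the chloride, base-induced loss of HCl could compete, or surplus aryloxide could erode the configuration of the product by degenerate displacement. The fallback sets out from 7 and comes back to the route at 16. Commercial (R)-tert-butyldimethylsilyl glycidyl ether would be opened at its CH2 terminus with 3,4-dimethoxyphenylmagnesium bromide and catalytic CuI (THF, −30 °C) to give (2R)-1-[tert-butyl(dimethyl)silyl]oxy-3-(3,4-dimethoxyphenyl)propan-2-ol F1. Mitsunobu etherification of this alcohol with eugenol 7 (PPh3, DIAD, toluene, 0 °C → rt) should invert C8 and give tert-butyl{[(2S)-2-(4-allyl-2-methoxyphenoxy)-3-(3,4-dimethoxyphenyl)propyl]oxy}dimethylsilane F2. 9-BBN would convert the allyl group into the B-alkyl-9-BBN adduct F3, which H2O2/NaOH would oxidise to 3-[4-({(2S)-1-[tert-butyl(dimethyl)silyl]oxy-3-(3,4-dimethoxyphenyl)propan-2-yl}oxy)-3-methoxyphenyl]propan-1-ol F4. Bu4NF in THF would then remove the silyl group and give 16.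

Step 3. While boron sits β to the aryloxy group, the C8–O bond may be lost by boron-assisted β-elimination, during the hydroboration period or at the onset of the basic oxidation. Capture of the carbenoid by the hindered boronate may also be incomplete. The fallback sets out from 11 and comes back at 16, and it separates the two C–B oxidations. Compound 11 would be homologated with 12 and n-BuLi as before (through 13 and 14), and the cold mixture oxidised at once with NaBO3·4H2O in THF/H2O to give (2S)-2-(4-allyl-2-methoxyphenoxy)-3-(3,4-dimethoxyphenyl)propan-1-ol F5. This boron-free alcohol would then be treated with excess 9-BBN to give the O,C-bis(9-BBN) adduct F6, and H2O2/NaOH should turn that into 16. If 14 did not survive even this short lifetime, the Mitsunobu sequence given for step 2 would apply.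

Step 1. Wurtz-type homocoupling may consume the electron-rich benzylic chloride during magnesium insertion, and the free benzylboronic acid may lose boron by air oxidation or protonolysis before it is esterified. The fallback sets out from 2 and comes back at 5. Commercial 3,4-dimethoxyphenylboronic acid would be condensed with diol 2 (MgSO4, Et2O, rt) to give (4R,5R)-4,5-dicyclohexyl-2-(3,4-dimethoxyphenyl)-1,3,2-dioxaborolane F7. One Matteson CH2 insertion with bromochloromethane 12 and n-BuLi (THF, −78 °C → rt, aryl migration through 13) should then give 5.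

**Further compounds**

F1 | step 2 | (2R)-1-[tert-butyl(dimethyl)silyl]oxy-3-(3,4-dimethoxyphenyl)propan-2-ol | COc1ccc(C[C@H](CO[Si](C)(C)C(C)(C)C)O)cc1OC
F2 | step 2 | tert-butyl{[(2S)-2-(4-allyl-2-methoxyphenoxy)-3-(3,4-dimethoxyphenyl)propyl]oxy}dimethylsilane | COc1ccc(C[C@@H](CO[Si](C)(C)C(C)(C)C)Oc2ccc(CC=C)cc2OC)cc1OC
F3 | step 2 | B-alkyl-9-BBN adduct of F2 | COc1ccc(C[C@@H](CO[Si](C)(C)C(C)(C)C)Oc2ccc(CCCB3C4CCCC3CCC4)cc2OC)cc1OC
F4 | step 2 | 3-[4-({(2S)-1-[tert-butyl(dimethyl)silyl]oxy-3-(3,4-dimethoxyphenyl)propan-2-yl}oxy)-3-methoxyphenyl]propan-1-ol | COc1ccc(C[C@@H](CO[Si](C)(C)C(C)(C)C)Oc2ccc(CCCO)cc2OC)cc1OC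
F5 | step 3 | (2S)-2-(4-allyl-2-methoxyphenoxy)-3-(3,4-dimethoxyphenyl)propan-1-ol | COc1ccc(C[C@@H](CO)Oc2ccc(CC=C)cc2OC)cc1OC
F6 | step 3 | O,C-bis(9-BBN) adduct of F5 | COc1ccc(C[C@@H](COB2C3CCCC2CCC3)Oc2ccc(CCCB3C4CCCC3CCC4)cc2OC)cc1OC
F7 | step 1 | (4R,5R)-4,5-dicyclohexyl-2-(3,4-dimethoxyphenyl)-1,3,2-dioxaborolane | COc1ccc(B2O[C@H](C3CCCCC3)[C@@H](C3CCCCC3)O2)cc1OC
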